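Cuts: the Z-alkene is traced back to a diarylalkyne and the seven phenols to methyl ethers. In each dihydrofuran three bonds are then cut (aryl–C3, C3–C2, C2–O1), first in the ring fused to ring A (the ring that carries the styryl arm), then in the ring fused to ring B.
Enabling feature: each dihydrofuran (O1, C2, C3, C3a, C7a) is a four-atom o-quinone methide (O1=C7a–C3a=C3, C3 being a diarylmethine carbon beside a phenolic oxygen) closed by the one-carbon 4-oxybenzylidene unit C2. Rings A and B share one pattern (C3a lies between the O1-bearing C7a and a carbon-substituted C4, with oxygen at C6 para to C3a), so a single 2-bromo-6-hydroxy-4-methoxybenzaldehyde feeds both.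
Forward order: all six benzene rings are bought. An aryl Grignard reagent, an O-Boc salicylaldehyde and a sulfonium benzylide close the dihydrofuran on ring B. Its C4 bromide then becomes the aryl-magnesium of a second union of the same kind, which closes the dihydrofuran on ring A and completes the trimer. Demethylation and alkyne semihydrogenation finish the route.
Stereochemistry: C2/C3 of the ring-B unit (R,R) come from the (2R,5R)-2,5-dimethylthiolanium benzylide and C2/C3 of the ring-A unit (S,S) from its enantiomer. The trans relation in each ring comes from anti addition and invertive closure, and is also the thermodynamic result. The Z-alkene comes from syn addition of hydrogen.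

Key step: step 13

Assumption: the (2R,5R)-thiolanium benzylide is taken to give the (2R,3R) ring, by analogy with its benzylidene transfer to aldehydes; the bromine atom of the first annulation product allows an X-ray check, and if the sense is the reverse the two enantiomeric salts change places in the two annulations with nothing else altered.

Step 1
Reactants: 1 2-bromo-4,6-dimethoxybenzaldehyde
Product: 2 2-bromo-6-hydroxy-4-methoxybenzaldehyde
Conditions: BCl3 (1.2 equiv), CH2Cl2, −78 °C to rt; H2O
Reagents that add atoms: none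
Why: Chelation-directed ether cleavage: boron binds the formyl oxygen and the ortho methoxy oxygen in a six-membered chelate, so chloride removes only that methyl group while the para methoxy group and the bromide stay.

Step 2
Reactants: 2 2-bromo-6-hydroxy-4-methoxybenzaldehyde
Product: 3 tert-butyl (3-bromo-2-formyl-5-methoxyphenyl) carbonate
Conditions: Boc2O, i-Pr2NEt, DMAP (cat.), CH2Cl2, 0 °C to rt
Reagents that add atoms: di-tert-butyl dicarbonate, CC(C)(C)OC(=O)OC(=O)OC(C)(C)C
Why: DMAP-catalysed O-acylation of a phenol by Boc anhydride is the standard entry to O-Boc salicylaldehydes and runs under mild base that leaves the aldehyde and the bromide alone.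

Step 3
Reactants: 2 2-bromo-6-hydroxy-4-methoxybenzaldehyde; 4 1-ethynyl-4-methoxybenzene
Product: 5 2-hydroxy-4-methoxy-6-[(4-methoxyphenyl)ethynyl]benzaldehyde
Conditions: PdCl2(PPh3)2 (3 mol %), CuI (5 mol %), Et3N, DMF, 60 °C, degassed
Reagents that add atoms: none
Why: Sonogashira coupling: the ortho formyl group speeds oxidative addition into the C–Br bond, the hydrogen-bonded phenol is tolerated by the amine base, and because it lies meta to the new alkyne no cycloisomerisation to a benzofuran can follow.

Step 4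
Reactants: 5 2-hydroxy-4-methoxy-6-[(4-methoxyphenyl)ethynyl]benzaldehyde
Product: 6 tert-butyl {2-formyl-5-methoxy-3-[(4-methoxyphenyl)ethynyl]phenyl} carbonate
Conditions: Boc2O, i-Pr2NEt, DMAP (cat.), CH2Cl2, 0 °C to rt
Reagents that add atoms: di-tert-butyl dicarbonate, CC(C)(C)OC(=O)OC(=O)OC(C)(C)C
Why: The same DMAP-catalysed O-acylation as in step 2 applies, and the alkyne and the aldehyde are inert to it.

Step 5
Reactants: 7 1-bromo-3,5-dimethoxybenzene
Product: 8 3,5-dimethoxyphenylmagnesium bromide (titrated THF solution)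
Conditions: Mg turnings, I2 (crystal), THF, 40 °C to reflux
Reagents that add atoms: magnesium, [Mg]
Why: Classical Grignard formation by magnesium insertion into an aryl bromide, with methyl ethers inert and titration allowing exactly one equivalent to be dosed in step 12.

Step 6
Reactants: 9 (2S,5S)-hexane-2,5-diol
Product: 10 (2S,5S)-hexane-2,5-diyl dimethanesulfonate
Conditions: MsCl (2.5 equiv), Et3N (3 equiv), CH2Cl2, −20 to 0 °C
Reagents that add atoms: methanesulfonyl chloride, CS(=O)(=O)Cl
Why: Sulfonylation of the secondary alcohols takes place at oxygen only, so both C–O bonds and both (S) centres are retained.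

Step 7
Reactants: 10 (2S,5S)-hexane-2,5-diyl dimethanesulfonate
Product: 11 (2R,5R)-2,5-dimethylthiolane
Conditions: Na2S·9H2O, EtOH, rt; pentane extraction, distillation
Reagents that add atoms: sodium sulfide, [Na+].[Na+].[S-2]
Why: Double SN2 displacement by sulfide (intermolecular, then 5-exo-tet closure) inverts both carbons and turns the (S,S)-dimesylate into the C2-symmetric (R,R)-thiolane.

Step 8
Reactants: 11 (2R,5R)-2,5-dimethylthiolane; 12 4-methoxybenzyl bromide
Product: 13 (2R,5R)-1-(4-methoxybenzyl)-2,5-dimethylthiolan-1-ium tetrafluoroborate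
Conditions: CH2Cl2, 0 °C; AgBF4 (1.0 equiv), dark, 0 °C to rt; filtration, precipitation with Et2O
Reagents that add atoms: silver tetrafluoroborate, [Ag+].F[B-](F)(F)F
Why: S-alkylation of a thioether by a reactive benzylic bromide is driven by precipitation of silver bromide, and because the sulfide is C2-symmetric its two lone pairs are equivalent, sulfur is no stereocentre and a single salt forms.

Step 9
Reactants: 14 (2R,5R)-hexane-2,5-diol
Product: 15 (2R,5R)-hexane-2,5-diyl dimethanesulfonate
Conditions: MsCl (2.5 equiv), Et3N (3 equiv), CH2Cl2, −20 to 0 °C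
Reagents that add atoms: methanesulfonyl chloride, CS(=O)(=O)Cl
Why: O-sulfonylation as in step 6 retains both (R) centres.

Step 10
Reactants: 15 (2R,5R)-hexane-2,5-diyl dimethanesulfonate
Product: 16 (2S,5S)-2,5-dimethylthiolane
Conditions: Na2S·9H2O, EtOH, rt; pentane extraction, distillation
Reagents that add atoms: sodium sulfide, [Na+].[Na+].[S-2]
Why: Double SN2 displacement with inversion at both carbons, as in step 7, gives the enantiomeric C2-symmetric thiolane.

Step 11
Reactants: 16 (2S,5S)-2,5-dimethylthiolane; 12 4-methoxybenzyl bromide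
Product: 17 (2S,5S)-1-(4-methoxybenzyl)-2,5-dimethylthiolan-1-ium tetrafluoroborate
Conditions: CH2Cl2, 0 °C; AgBF4 (1.0 equiv), dark, 0 °C to rt; filtration, precipitation with Et2O
Reagents that add atoms: silver tetrafluoroborate, [Ag+].F[B-](F)(F)F
Why: The silver-assisted S-alkylation of step 8 is repeated on the enantiomeric sulfide and again gives a single salt.

Step 12
Reactants: 3 tert-butyl (3-bromo-2-formyl-5-methoxyphenyl) carbonate; 8 3,5-dimethoxyphenylmagnesium bromide; 13 (2R,5R)-1-(4-methoxybenzyl)-2,5-dimethylthiolan-1-ium tetrafluoroborate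
Product: 22 (2R,3R)-4-bromo-3-(3,5-dimethoxyphenyl)-6-methoxy-2-(4-methoxyphenyl)-2,3-dihydrobenzofuran, via sulfonium benzylide 18 (not isolated), via magnesium phenoxide carbonate 19 (not isolated), via o-quinone methide 20 (not isolated), via betaine 21 (not isolated)
Conditions: 3, THF, −78 °C, 8 (1.0 equiv), 30 min; 18 [from 13 (1.3 equiv), LiHMDS (1.25 equiv), THF, −78 °C] added by cannula; −78 to 0 °C; aq NH4Cl; recrystallisation to raise the enantiomeric purity
Reagents that add atoms: none
Why: Proposed new method: the Grignard reagent adds to the aldehyde at −78 °C, the alkoxide takes over the neighbouring Boc group to give 19, and on warming the magnesium phenoxide expels tert-butyl carbonate to give o-quinone methide 20, which the carbanion of benzylide 18 attacks at the exocyclic carbon (1,4-addition with rearomatisation) to give betaine 21 that closes 5-exo-tet by invertive displacement of the thiolane; C3 (R) is set by the face of 20 that the chiral ylide selects and C2 (R) by the open face of the ylide carbon followed by inversion, anti addition giving the trans ring; the closest known reaction types are organomagnesium-triggered o-quinone methide formation from O-Boc salicylaldehydes, [4+1] annulation of o-quinone methides with carbonyl-stabilised sulfonium ylides, and asymmetric benzylidene transfer from C2-symmetric thiolanium ylides to aldehydes.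

Step 13
Reactants: 22 (2R,3R)-4-bromo-3-(3,5-dimethoxyphenyl)-6-methoxy-2-(4-methoxyphenyl)-2,3-dihydrobenzofuran; 6 tert-butyl {2-formyl-5-methoxy-3-[(4-methoxyphenyl)ethynyl]phenyl} carbonate; 17 (2S,5S)-1-(4-methoxybenzyl)-2,5-dimethylthiolan-1-ium tetrafluoroborate
Product: 29 didehydro-miyabenol C heptamethyl ether (ring-A unit 2S,3S; ring-B unit 2R,3R; alkyne in place of the alkene), via aryllithium 23 (not isolated), via arylmagnesium bromide 24 (not isolated), via sulfonium benzylide 25 (not isolated), via magnesium phenoxide carbonate 26 (not isolated), via o-quinone methide 27 (not isolated), via betaine 28 (not isolated)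
Conditions: 22, t-BuLi (2.0 equiv), THF, −78 °C; MgBr2·OEt2 (1.1 equiv), −78 °C; 6 (1.0 equiv), −78 to −50 °C; 25 [from 17 (1.3 equiv), LiHMDS (1.25 equiv), THF, −78 °C] added by cannula at −78 °C; −78 to 0 °C; aq NH4Cl
Reagents that add atoms: none
Why: Proposed new method: bromine–lithium exchange (23) and transmetalation turn 22 into aryl-magnesium 24, which adds to the aldehyde of 6; the alkoxide takes over the neighbouring Boc group (26), and on warming the magnesium phenoxide expels tert-butyl carbonate to unveil o-quinone methide 27, whose exocyclic carbon is attacked by the carbanion of benzylide 25 (1,4-addition that rearomatises ring A) to give betaine 28. The only ring formed, the dihydrofuran fused to ring A, closes 5-exo-tet when the phenoxide oxygen of 28 displaces the thiolane at the benzylic carbon by SN2. The closest known reaction types are organomagnesium-triggered o-quinone methide generation from O-Boc salicylaldehydes, [4+1] annulation of o-quinone methides with carbonyl-stabilised sulfonium ylides to trans-2,3-dihydrobenzofurans, and asymmetric benzylidene transfer from C2-symmetric thiolanium ylides to aldehydes; new is their union in one flask with a semi-stabilised chiral benzylide. C3 (S) is fixed in the irreversible C–C bond formation by the face of 27 that the (2S,5S)-ylide selects, and C2 (S) by the open face of the ylide carbon followed by inversion in the closure, the anti betaine giving the trans ring. The step needs conjugate addition rather than epoxide formation, face selectivity at the exocyclic carbon against the bias of the resident (2R,3R) unit, and trans selectivity. The first is secured because no aldehyde is left when the ylide enters, the second is helped by the C4 alkynyl group, which should hold the bulky ring-B aryl group on the carbonyl side so that 27 reacts as one geometric isomer, and the third is backed by the thermodynamic preference for trans, since C2 can still be equilibrated through its 4-methoxybenzyl cation without touching C3.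

Step 14
Reactants: 29 didehydro-miyabenol C heptamethyl ether
Product: 30 didehydro-miyabenol C (heptaphenol alkyne)
Conditions: BBr3 (1 M in CH2Cl2, 14 equiv), CH2Cl2, −78 °C to rt; poured into ice-cold pH 7 phosphate buffer
Reagents that add atoms: none
Why: Boron tribromide ether cleavage activates each aryl methyl ether at oxygen for demethylation by bromide, methoxy-substituted diarylalkynes without an ortho heteroatom nucleophile tolerate the reagent, no protic acid is present until the buffered quench, and any reversible ionisation of a C2–O bond re-closes to the more stable trans ring while C3 stays untouched.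

Step 15
Reactants: 30 didehydro-miyabenol C (heptaphenol alkyne)
Product: 31 cis-miyabenol C
Conditions: H2 (1 atm), Lindlar catalyst (5% Pd/CaCO3, Pb-poisoned), quinoline, EtOAc–MeOH, rt, dark, stopped after one equivalent of H2
Reagents that add atoms: none
Why: Lindlar semihydrogenation delivers both hydrogens to one face of the adsorbed diarylalkyne and so gives the Z-alkene, lead and quinoline hold back over-reduction and isomerisation, the benzylic C–O bonds are not hydrogenolysed under these mild conditions, and exclusion of light prevents Z-to-E isomerisation.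

Compound list
1 | 2-bromo-4,6-dimethoxybenzaldehyde | COc1cc(OC)c(C=O)c(Br)c1 | starting material
2 | 2-bromo-6-hydroxy-4-methoxybenzaldehyde | COc1cc(O)c(C=O)c(Br)c1 | intermediate
3 | tert-butyl (3-bromo-2-formyl-5-methoxyphenyl) carbonate (ring-B block) | COc1cc(OC(=O)OC(C)(C)C)c(C=O)c(Br)c1 | intermediate
4 | 1-ethynyl-4-methoxybenzene (4-ethynylanisole) | COc1ccc(C#C)cc1 | starting material
5 | 2-hydroxy-4-methoxy-6-[(4-methoxyphenyl)ethynyl]benzaldehyde | COc1ccc(C#Cc2cc(OC)cc(O)c2C=O)cc1 | intermediate
6 | tert-butyl {2-formyl-5-methoxy-3-[(4-methoxyphenyl)ethynyl]phenyl} carbonate (ring-A block) | COc1ccc(C#Cc2cc(OC)cc(OC(=O)OC(C)(C)C)c2C=O)cc1 | intermediate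
7 | 1-bromo-3,5-dimethoxybenzene | COc1cc(Br)cc(OC)c1 | starting material
8 | 3,5-dimethoxyphenylmagnesium bromide | COc1cc([Mg]Br)cc(OC)c1 | intermediate
9 | (2S,5S)-hexane-2,5-diol | C[C@H](O)CC[C@H](C)O | starting material
10 | (2S,5S)-hexane-2,5-diyl dimethanesulfonate | C[C@H](OS(C)(=O)=O)CC[C@H](C)OS(C)(=O)=O | intermediate
11 | (2R,5R)-2,5-dimethylthiolane | S1[C@H](C)CC[C@H]1C | intermediate
12 | 4-methoxybenzyl bromide | COc1ccc(CBr)cc1 | starting material
13 | (2R,5R)-1-(4-methoxybenzyl)-2,5-dimethylthiolan-1-ium tetrafluoroborate | COc1ccc(C[S+]2[C@H](C)CC[C@H]2C)cc1.F[B-](F)(F)F | intermediate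
14 | (2R,5R)-hexane-2,5-diol | C[C@@H](O)CC[C@@H](C)O | starting material
15 | (2R,5R)-hexane-2,5-diyl dimethanesulfonate | C[C@@H](OS(C)(=O)=O)CC[C@@H](C)OS(C)(=O)=O | intermediate
16 | (2S,5S)-2,5-dimethylthiolane | S1[C@@H](C)CC[C@@H]1C | intermediate
17 | (2S,5S)-1-(4-methoxybenzyl)-2,5-dimethylthiolan-1-ium tetrafluoroborate | COc1ccc(C[S+]2[C@@H](C)CC[C@@H]2C)cc1.F[B-](F)(F)F | intermediate
18 | 4-methoxybenzylide of 13: [(2R,5R)-2,5-dimethylthiolan-1-ium-1-yl](4-methoxyphenyl)methanide | COc1ccc([CH-][S+]2[C@H](C)CC[C@H]2C)cc1 | intermediate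
19 | bromomagnesium 3-bromo-2-[(tert-butoxycarbonyloxy)(3,5-dimethoxyphenyl)methyl]-5-methoxyphenoxide (carbinol carbon not controlled) | COc1cc(O[Mg]Br)c(C(OC(=O)OC(C)(C)C)c2cc(OC)cc(OC)c2)c(Br)c1 | intermediate
20 | 5-bromo-6-(3,5-dimethoxybenzylidene)-3-methoxycyclohexa-2,4-dien-1-one, aryl group expected on the carbonyl side | O=C1C=C(OC)C=C(Br)/C1=C/c1cc(OC)cc(OC)c1 | intermediate
21 | 3-bromo-2-{(1R,2S)-1-(3,5-dimethoxyphenyl)-2-[(2R,5R)-2,5-dimethylthiolan-1-ium-1-yl]-2-(4-methoxyphenyl)ethyl}-5-methoxyphenoxide | [O-]c1cc(OC)cc(Br)c1[C@@H](c1cc(OC)cc(OC)c1)[C@@H](c1ccc(OC)cc1)[S+]1[C@H](C)CC[C@H]1C | intermediate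
22 | (2R,3R)-4-bromo-3-(3,5-dimethoxyphenyl)-6-methoxy-2-(4-methoxyphenyl)-2,3-dihydrobenzofuran (trans) | Brc1cc(OC)cc2c1[C@@H](c1cc(OC)cc(OC)c1)[C@H](c1ccc(OC)cc1)O2 | intermediate
23 | 4-lithio analogue of 22, (2R,3R) | [Li]c1cc(OC)cc2c1[C@@H](c1cc(OC)cc(OC)c1)[C@H](c1ccc(OC)cc1)O2 | intermediate
24 | 4-(bromomagnesio) analogue of 22, (2R,3R) | Br[Mg]c1cc(OC)cc2c1[C@@H](c1cc(OC)cc(OC)c1)[C@H](c1ccc(OC)cc1)O2 | intermediate
25 | 4-methoxybenzylide of 17: [(2S,5S)-2,5-dimethylthiolan-1-ium-1-yl](4-methoxyphenyl)methanide | COc1ccc([CH-][S+]2[C@@H](C)CC[C@@H]2C)cc1 | intermediate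
26 | bromomagnesium phenoxide of ring A carrying the O-Boc diarylcarbinol to the (2R,3R)-dihydrobenzofuran-4-yl unit (carbinol carbon not controlled) | COc1ccc(C#Cc2cc(OC)cc(O[Mg]Br)c2C(OC(=O)OC(C)(C)C)c2cc(OC)cc3c2[C@@H](c2cc(OC)cc(OC)c2)[C@H](c2ccc(OC)cc2)O3)cc1 | intermediate
27 | 3-methoxy-5-[(4-methoxyphenyl)ethynyl]cyclohexa-2,4-dien-1-one with a 6-arylmethylidene group, aryl = the (2R,3R)-dihydrobenzofuran-4-yl unit of 22, expected on the carbonyl side | O=C1C=C(OC)C=C(C#Cc2ccc(OC)cc2)/C1=C/c1cc(OC)cc2c1[C@@H](c1cc(OC)cc(OC)c1)[C@H](c1ccc(OC)cc1)O2 | intermediate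
28 | ring-A phenoxide / (2S,5S)-thiolanium betaine, (1S) at the future C3 and (2R) at the sulfonium-bearing carbon | [O-]c1cc(OC)cc(C#Cc2ccc(OC)cc2)c1[C@H](c1cc(OC)cc2c1[C@@H](c1cc(OC)cc(OC)c1)[C@H](c1ccc(OC)cc1)O2)[C@H](c1ccc(OC)cc1)[S+]1[C@@H](C)CC[C@@H]1C | intermediate
29 | (2S,3S)-3-[(2R,3R)-3-(3,5-dimethoxyphenyl)-6-methoxy-2-(4-methoxyphenyl)-2,3-dihydrobenzofuran-4-yl]-6-methoxy-2-(4-methoxyphenyl)-4-[(4-methoxyphenyl)ethynyl]-2,3-dihydrobenzofuran | COc1ccc(C#Cc2cc(OC)cc3c2[C@H](c2cc(OC)cc4c2[C@@H](c2cc(OC)cc(OC)c2)[C@H](c2ccc(OC)cc2)O4)[C@@H](c2ccc(OC)cc2)O3)cc1 | intermediate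
30 | (2S,3S)-3-[(2R,3R)-3-(3,5-dihydroxyphenyl)-6-hydroxy-2-(4-hydroxyphenyl)-2,3-dihydrobenzofuran-4-yl]-2-(4-hydroxyphenyl)-4-[(4-hydroxyphenyl)ethynyl]-2,3-dihydrobenzofuran-6-ol | Oc1ccc(C#Cc2cc(O)cc3c2[C@H](c2cc(O)cc4c2[C@@H](c2cc(O)cc(O)c2)[C@H](c2ccc(O)cc2)O4)[C@@H](c2ccc(O)cc2)O3)cc1 | intermediate
31 | cis-miyabenol C: as 30 with a (Z)-2-(4-hydroxyphenyl)ethenyl group at C4 of the ring-A unit | Oc1ccc(/C=C\c2cc(O)cc3c2[C@H](c2cc(O)cc4c2[C@@H](c2cc(O)cc(O)c2)[C@H](c2ccc(O)cc2)O4)[C@@H](c2ccc(O)cc2)O3)cc1 | target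

Total step count: 15.
Longest linear sequence: 7 steps (9 → 10 → 11 → 13 → 22 → 29 → 30 → 31, i.e. steps 6, 7, 8, 12, 13, 14, 15). Counted from aldehyde 1 the sequence is 6 steps.

Steps most likely to fail

1. Step 13 (key step).
What may go wrong:
- sluggish addition of the hindered aryl-magnesium to the doubly ortho-substituted aldehyde;
- release of the quinone methide before the ylide is at hand, with dimerisation or capture by unreacted aryl-magnesium;
- decay of the semi-stabilised ylide by sigmatropic rearrangement or β-elimination during warming;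
- mismatched facial selectivity against the resident stereocentres.

Fallback (known chemistry; sets out from 5 and 22, returns at 29): the C3–C2 and C2–O bonds are made one at a time by carbonyl homologation. Phenol 5 is capped with MOMCl/i-Pr2NEt as the methoxymethyl ether F1. Aryllithium 23, generated from 22 as in step 13, is added to it to give the diarylcarbinol F2, which Dess–Martin periodinane oxidises to the diaryl ketone F3. Corey–Chaykovsky methylenation with dimethylsulfonium methylide gives the 1,1-diaryloxirane F4, a zinc iodide-induced Meinwald rearrangement gives the diarylacetaldehyde F5, and addition of 4-methoxyphenylmagnesium bromide gives the triarylethanol F6. Methanolic HCl then removes the MOM group and ionises the 4-methoxybenzylic alcohol, and the freed phenol closes the thermodynamically preferred trans ring. C3 now arises under substrate control only, so 29 has to be separated by chromatography from its ring-A (2R,3R) diastereomer F7.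

2. Step 12.
What may go wrong:
- a second Grignard addition to the quinone methide if the dosing is not exact;
- quinone methide dimerisation;
- loss of the ylide before the quinone methide is released;
- low or reversed enantioselectivity, and incomplete trans selectivity.

Fallback (known chemistry; sets out from 2, 8 and 12, returns at 22): the C2–C3 bond is made by an enantioselective carbene C–H insertion. Phenol 2 is alkylated with 12 (K2CO3, DMF) to the 4-methoxybenzyl ether F8, Grignard reagent 8 adds to give the benzhydrol F9, and MnO2 gives the benzophenone F10. Hydrazine hydrate with acetic acid in hot ethanol gives the hydrazone F11, and MnO2 oxidises it to the diaryldiazomethane F12. A chiral dirhodium tetracarboxylate, Rh2(PTAD)4 in the enantiomeric form that leads to 3R, promotes donor/donor carbene insertion into the OCH2Ar group to give the cis-(2S,3R)-dihydrobenzofuran F13. Brief exposure to TFA in CH2Cl2 epimerises C2 through the 4-methoxybenzyl cation and delivers the trans compound 22.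

3. Step 14.
What may go wrong:
- bromoboration or protonation of the electron-rich triple bond, followed by attack of the neighbouring ring B (closure of a seven-membered ring);
- irreversible Friedel–Crafts capture after ionisation of a C2–O bond;
- incomplete cleavage of seven ethers.

Fallback (sets out from 3, 24 and 25, returns at 30): the triple bond is brought in only after the ethers are gone. Aryl-magnesium 24 is added to bromo carbonate 3 in place of 6 and the protocol of step 13 is followed with ylide 25. This passes through the magnesium phenoxide carbonate F14, the o-quinone methide F15 and the betaine F16 to the bromo trimer hexamethyl ether F17. Boron tribromide now meets no alkyne and gives the bromo hexaphenol F18. Acetic anhydride in pyridine gives the hexaacetate F19, and a Sonogashira coupling with commercial 4-ethynylphenyl acetate (Pd/Cu, Et3N) gives the heptaacetate F20. Potassium carbonate in methanol at 0 °C under argon then gives the heptaphenol 30.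

Further compounds
F1 | step 13 | 4-methoxy-2-(methoxymethoxy)-6-[(4-methoxyphenyl)ethynyl]benzaldehyde | COCOc1cc(OC)cc(C#Cc2ccc(OC)cc2)c1C=O
F2 | step 13 | diarylcarbinol from 23 and F1 (carbinol carbon not controlled) | COCOc1cc(OC)cc(C#Cc2ccc(OC)cc2)c1C(O)c1cc(OC)cc2c1[C@@H](c1cc(OC)cc(OC)c1)[C@H](c1ccc(OC)cc1)O2
F3 | step 13 | diaryl ketone from F2 | COCOc1cc(OC)cc(C#Cc2ccc(OC)cc2)c1C(=O)c1cc(OC)cc2c1[C@@H](c1cc(OC)cc(OC)c1)[C@H](c1ccc(OC)cc1)O2
F4 | step 13 | 1,1-diaryloxirane from F3 (new centre not controlled) | COCOc1cc(OC)cc(C#Cc2ccc(OC)cc2)c1C1(CO1)c1cc(OC)cc2c1[C@@H](c1cc(OC)cc(OC)c1)[C@H](c1ccc(OC)cc1)O2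
F5 | step 13 | diarylacetaldehyde from F4 (new centre not controlled) | COCOc1cc(OC)cc(C#Cc2ccc(OC)cc2)c1C(C=O)c1cc(OC)cc2c1[C@@H](c1cc(OC)cc(OC)c1)[C@H](c1ccc(OC)cc1)O2
F6 | step 13 | 2,2-diaryl-1-(4-methoxyphenyl)ethanol from F5 (new centres not controlled) | COCOc1cc(OC)cc(C#Cc2ccc(OC)cc2)c1C(C(O)c1ccc(OC)cc1)c1cc(OC)cc2c1[C@@H](c1cc(OC)cc(OC)c1)[C@H](c1ccc(OC)cc1)O2
F7 | step 13 | diastereomer of 29 with the ring-A unit (2R,3R) | COc1ccc(C#Cc2cc(OC)cc3c2[C@@H](c2cc(OC)cc4c2[C@@H](c2cc(OC)cc(OC)c2)[C@H](c2ccc(OC)cc2)O4)[C@H](c2ccc(OC)cc2)O3)cc1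
F8 | step 12 | 2-bromo-4-methoxy-6-[(4-methoxybenzyl)oxy]benzaldehyde | COc1ccc(COc2cc(OC)cc(Br)c2C=O)cc1
F9 | step 12 | {2-bromo-4-methoxy-6-[(4-methoxybenzyl)oxy]phenyl}(3,5-dimethoxyphenyl)methanol (racemic) | COc1ccc(COc2cc(OC)cc(Br)c2C(O)c2cc(OC)cc(OC)c2)cc1
F10 | step 12 | {2-bromo-4-methoxy-6-[(4-methoxybenzyl)oxy]phenyl}(3,5-dimethoxyphenyl)methanone | COc1ccc(COc2cc(OC)cc(Br)c2C(=O)c2cc(OC)cc(OC)c2)cc1
F11 | step 12 | hydrazone of F10 | COc1ccc(COc2cc(OC)cc(Br)c2C(=NN)c2cc(OC)cc(OC)c2)cc1
F12 | step 12 | diaryldiazomethane from F11 | COc1ccc(COc2cc(OC)cc(Br)c2C(=[N+]=[N-])c2cc(OC)cc(OC)c2)cc1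
F13 | step 12 | (2S,3R)-4-bromo-3-(3,5-dimethoxyphenyl)-6-methoxy-2-(4-methoxyphenyl)-2,3-dihydrobenzofuran (cis) | Brc1cc(OC)cc2c1[C@@H](c1cc(OC)cc(OC)c1)[C@@H](c1ccc(OC)cc1)O2
F14 | step 14 | bromo analogue of 26 (carbinol carbon not controlled) | COc1cc(O[Mg]Br)c(C(OC(=O)OC(C)(C)C)c2cc(OC)cc3c2[C@@H](c2cc(OC)cc(OC)c2)[C@H](c2ccc(OC)cc2)O3)c(Br)c1
F15 | step 14 | bromo analogue of 27 | O=C1C=C(OC)C=C(Br)/C1=C/c1cc(OC)cc2c1[C@@H](c1cc(OC)cc(OC)c1)[C@H](c1ccc(OC)cc1)O2
F16 | step 14 | bromo analogue of 28 | [O-]c1cc(OC)cc(Br)c1[C@H](c1cc(OC)cc2c1[C@@H](c1cc(OC)cc(OC)c1)[C@H](c1ccc(OC)cc1)O2)[C@H](c1ccc(OC)cc1)[S+]1[C@@H](C)CC[C@@H]1C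
F17 | step 14 | (2S,3S)-4-bromo-3-[(2R,3R)-3-(3,5-dimethoxyphenyl)-6-methoxy-2-(4-methoxyphenyl)-2,3-dihydrobenzofuran-4-yl]-6-methoxy-2-(4-methoxyphenyl)-2,3-dihydrobenzofuran | Brc1cc(OC)cc2c1[C@H](c1cc(OC)cc3c1[C@@H](c1cc(OC)cc(OC)c1)[C@H](c1ccc(OC)cc1)O3)[C@@H](c1ccc(OC)cc1)O2
F18 | step 14 | hexaphenol of F17 | Brc1cc(O)cc2c1[C@H](c1cc(O)cc3c1[C@@H](c1cc(O)cc(O)c1)[C@H](c1ccc(O)cc1)O3)[C@@H](c1ccc(O)cc1)O2
F19 | step 14 | hexaacetate of F18 | Brc1cc(OC(C)=O)cc2c1[C@H](c1cc(OC(C)=O)cc3c1[C@@H](c1cc(OC(C)=O)cc(OC(C)=O)c1)[C@H](c1ccc(OC(C)=O)cc1)O3)[C@@H](c1ccc(OC(C)=O)cc1)O2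
F20 | step 14 | heptaacetate of 30 | CC(=O)Oc1ccc(C#Cc2cc(OC(C)=O)cc3c2[C@H](c2cc(OC(C)=O)cc4c2[C@@H](c2cc(OC(C)=O)cc(OC(C)=O)c2)[C@H](c2ccc(OC(C)=O)cc2)O4)[C@@H](c2ccc(OC(C)=O)cc2)O3)cc1
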